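**Plan**

- Retrosynthesis: the C2–O bond is traced back to a C2–B bond (stereoretentive oxidation). The bond from the 2,4,6-trimethoxyphenyl ring carbon to C1 and the bond C2–C3 are then cut together, leading back to a vinyl group on boron, an aryl bromide and a benzylboronate. The benzylic C3–B bond comes from a benzyl chloride.
- Forward: no ring is formed. Benzyl chloride 1 gives benzylboronate 2. Vinylmagnesium bromide 3 and aryl bromide 4 are then joined with 2, through the four-coordinate vinylborate 5, in a three-component Pd-catalysed conjunctive cross-coupling to boronic ester 6. Oxidation gives hypophaol 7.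
- Stereochemistry: the only stereocentre (C2, S) is set by the chiral Pd–MandyPhos catalyst during the 1,2-metallate shift and is carried into the C–O bond with retention.
- Enabling feature: the carbinol carbon C2 lies between two methylenes, C1 (bonded to the ring carbon between the two ortho-methoxy groups of the trimethoxyphenyl ring) and C3 (bonded to the 3,4-dimethoxyphenyl ring). C1–C2 is therefore a latent B-vinyl group, C2–O a latent C2–B bond, the C3 benzyl group a group that can migrate from boron to C2, and the trimethoxyphenyl ring carbon an sp2 carbon that palladium can deliver to C1.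

Key step: step 2

Assumption: the (Sp,Sp) antipode of MandyPhos is taken to deliver (S)-C2; this sense of induction is not derived here and is to be checked on the first batch (Mosher ester analysis of 7). If the (R)-product is formed, the (Rp,Rp) antipode is used under otherwise identical conditions.

**Step 1**
Reactants: 1 3,4-dimethoxybenzyl chloride
Product: 2 2-(3,4-dimethoxybenzyl)-4,4,5,5-tetramethyl-1,3,2-dioxaborolane
Conditions: B2pin2 (1.1 equiv), Pd(dba)2 (3 mol%), P(4-MeOC6H4)3 (6 mol%), KOAc (1.5 equiv), toluene, 50 °C
Reagents that add atoms: bis(pinacolato)diboron, CC1(C)OB(OC1(C)C)B1OC(C)(C)C(C)(C)O1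
Why: Miyaura borylation of a benzylic chloride (oxidative addition to C–Cl, acetate-assisted transmetalation with B2pin2, C–B reductive elimination); the aryl methyl ethers are inert and no stereocentre is involved.

**Step 2**
Reactants: 2 2-(3,4-dimethoxybenzyl)-4,4,5,5-tetramethyl-1,3,2-dioxaborolane; 3 vinylmagnesium bromide; 4 2-bromo-1,3,5-trimethoxybenzene
Product: 6 (S)-2-[1-(3,4-dimethoxyphenyl)-3-(2,4,6-trimethoxyphenyl)propan-2-yl]-4,4,5,5-tetramethyl-1,3,2-dioxaborolane, via vinylborate magnesium salt 5 (not isolated)
Conditions: 3 (1.0 equiv, 1.0 M in THF), THF, 0 °C → rt; then NaOTf (2 equiv), Pd(OAc)2 (2 mol%), (Sp,Sp)-MandyPhos (2.4 mol%), 4 (1.05 equiv), degassed THF, 40–60 °C; neutral aqueous work-up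
Reagents that add atoms: none
Why: Oxidative addition of 4 to Pd(0)–MandyPhos and bromide abstraction by NaOTf give a cationic arylpalladium(II) that binds the vinyl group of borate 5 and, acting as a π-acid, induces anti 1,2-migration of the 3,4-dimethoxybenzyl group from boron to the boron-bearing carbon with Pd–C bond formation at the terminal CH2; C(sp2)–C(sp3) reductive elimination then joins that CH2 to the trimethoxyphenyl ring carbon. The closest known reaction type is the Pd/MandyPhos-catalysed enantioselective conjunctive cross-coupling of Grignard-derived vinylboron ate complexes with aryl bromides or triflates in the presence of NaOTf. No ring is closed. The new stereocentre C2 is set under catalyst control: the chiral ligand selects the π-face of the prochiral vinyl group to which palladium binds, and the migration anti to palladium is stereospecific. The step needs the metallate shift to outrun direct boron-to-palladium transfer of the benzyl or vinyl group (Suzuki-type products) and β-hydride elimination of the alkylpalladium; the four-coordinate, strongly nucleophilic vinylborate, the halide-free cationic palladium centre with a wide-bite-angle ligand and the fast reductive elimination of the electron-rich di-ortho-substituted aryl group are what should secure it. Regiochemistry is fixed by the substrate, since boron marks the migration terminus and leaves only the terminal CH2 for the aryl group.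

**Step 3**
Reactants: 6 (S)-2-[1-(3,4-dimethoxyphenyl)-3-(2,4,6-trimethoxyphenyl)propan-2-yl]-4,4,5,5-tetramethyl-1,3,2-dioxaborolane
Product: 7 hypophaol, (S)-1-(3,4-dimethoxyphenyl)-3-(2,4,6-trimethoxyphenyl)propan-2-ol
Conditions: 30% H2O2, 3 M NaOH, THF, 0 °C → rt
Reagents that add atoms: hydrogen peroxide, OO
Why: Oxidation of a secondary alkylboronic ester by hydroperoxide (boronate formation, 1,2-shift of carbon from boron to oxygen, borate hydrolysis) proceeds with retention, so the (S)-C–B bond becomes the (S)-C–O bond; the aryl methyl ethers are stable to basic peroxide.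

**Compound list**

1 | 3,4-dimethoxybenzyl chloride (4-(chloromethyl)-1,2-dimethoxybenzene) | COc1ccc(CCl)cc1OC | starting material
2 | 2-(3,4-dimethoxybenzyl)-4,4,5,5-tetramethyl-1,3,2-dioxaborolane | COc1ccc(CB2OC(C)(C)C(C)(C)O2)cc1OC | intermediate
3 | vinylmagnesium bromide | C=C[Mg]Br | starting material
4 | 2-bromo-1,3,5-trimethoxybenzene | COc1cc(OC)c(Br)c(OC)c1 | starting material
5 | bromomagnesium (3,4-dimethoxybenzyl)(pinacolato)(vinyl)borate (vinylborate magnesium salt) | C=C[B-]1(Cc2ccc(OC)c(OC)c2)OC(C)(C)C(C)(C)O1.Br[Mg+] | intermediate
6 | (S)-2-[1-(3,4-dimethoxyphenyl)-3-(2,4,6-trimethoxyphenyl)propan-2-yl]-4,4,5,5-tetramethyl-1,3,2-dioxaborolane | COc1cc(OC)c(C[C@@H](B2OC(C)(C)C(C)(C)O2)Cc2ccc(OC)c(OC)c2)c(OC)c1 | intermediate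
7 | hypophaol, (S)-1-(3,4-dimethoxyphenyl)-3-(2,4,6-trimethoxyphenyl)propan-2-ol | COc1cc(OC)c(C[C@@H](O)Cc2ccc(OC)c(OC)c2)c(OC)c1 | target

**Summary**

Total step count: 3. Longest linear sequence: 3 steps (1 → 2 → 6 → 7).

**Steps most likely to fail**

1. Step 2. The risks are direct boron-to-palladium transfer of the benzyl or vinyl group outrunning the metallate shift, sluggish oxidative addition of the electron-rich di-ortho-substituted bromide, and eroded facial selectivity at the crowded arylpalladium centre. The fallback sets out from 4 and comes back at 7. Compound 4 is converted with magnesium in THF into 2,4,6-trimethoxyphenylmagnesium bromide F1. Under CuI catalysis (10 mol%, THF, −30 → 0 °C) F1 should open (S)-2-(3,4-dimethoxybenzyl)oxirane F2 at its unsubstituted ring carbon, giving 7 directly after aqueous work-up; C2 is not touched, so its configuration is retained. F2 would be obtained from commercial methyl eugenol (4-allyl-1,2-dimethoxybenzene) by mCPBA epoxidation to racemic 2-(3,4-dimethoxybenzyl)oxirane F3, followed by Jacobsen hydrolytic kinetic resolution (0.55 equiv water). The (salen)Co(III)OAc antipode that leaves the (S)-epoxide unreacted is used; this is expected to be the (S,S)-catalyst, to be confirmed.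

2. Step 1. The risks are Wurtz-type homocoupling of the electron-rich benzylic chloride at palladium and protodeboronation of the electron-rich benzylboronate during purification. The fallback sets out from 1 and comes back at 2. Compound 1 is added slowly to activated magnesium in THF at 0 °C in the presence of 2-isopropoxy-4,4,5,5-tetramethyl-1,3,2-dioxaborolane (Barbier mode). The transient 3,4-dimethoxybenzylmagnesium chloride F4 is thereby trapped at boron as it forms, and 2 is obtained after aqueous work-up and distillation instead of chromatography.

3. Step 3. The risk is slow peroxide attack at the flanked secondary boronate, with protodeboronation on prolonged exposure to base. The fallback sets out from 6 and comes back at 7. Compound 6 is treated with KHF2 in MeOH/H2O to give potassium [(S)-1-(3,4-dimethoxyphenyl)-3-(2,4,6-trimethoxyphenyl)propan-2-yl]trifluoroborate F5, which is purified by precipitation. F5 is then oxidised with Oxone in acetone/H2O at room temperature under near-neutral conditions, again with retention at C2, to give 7.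

**Further compounds**

F1 | step 2 | 2,4,6-trimethoxyphenylmagnesium bromide | COc1cc(OC)c([Mg]Br)c(OC)c1
F2 | step 2 | (S)-2-(3,4-dimethoxybenzyl)oxirane | C1[C@@H](O1)Cc1ccc(OC)c(OC)c1
F3 | step 2 | racemic 2-(3,4-dimethoxybenzyl)oxirane | COc1ccc(CC2CO2)cc1OC
F4 | step 1 | 3,4-dimethoxybenzylmagnesium chloride | COc1ccc(C[Mg]Cl)cc1OC
F5 | step 3 | potassium [(S)-1-(3,4-dimethoxyphenyl)-3-(2,4,6-trimethoxyphenyl)propan-2-yl]trifluoroborate | COc1cc(OC)c(C[C@@H]([B-](F)(F)F)Cc2ccc(OC)c(OC)c2)c(OC)c1.[K+]
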